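The plan builds the central phenol ring E last, between two finished chromones. In ring E the oxygen on E-C4 sits ortho to E-C3 (bonded to C3 of the 7-methoxychromone, unit 1) and para to E-C1 (bonded to C2 of the 5,7-dihydroxychromone, unit 2). This 1,3,4-pattern is what a 1-amino-3-siloxy diene imprints on an acceptor alkyne. One heating step forms E-C2–E-C3 and E-C1–E-C6, expels dimethylamine and delivers aromatic ring E as its silyl ether, so the crowded E-C3–C3 bond is never made by coupling. The precursors are a (1E,3Z)-diene carried on C3 of the protected unit 1 flavone and 2-ethynyl-5,7-bis(benzyloxy)chromone.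

Key step: step 11

Labels: unit 1 is the 2-aryl-5-hydroxy-7-methoxychromone and unit 2 is the 5,7-dihydroxychromone. In ring E, E-C1 carries unit 2, E-C3 carries unit 1 and E-C4 carries oxygen.
Remark: the target has no stereocentre, and rotation about the E-C3–C3 axis is assumed fast enough that atropisomers need not be addressed.

Step 1
Reactants: 1 1,3,5-trimethoxybenzene; 2 succinic anhydride
Product: 4 4-(2-hydroxy-4,6-dimethoxyphenyl)-4-oxobutanoic acid, via trimethoxyphenyl keto acid 3 (not isolated)
Conditions: AlCl3 (3.5 equiv), ClCH2CH2Cl, 0 °C → 45 °C; aq. HCl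
Reagents that add atoms: none
Why: Friedel–Crafts succinoylation of the symmetrical, strongly activated arene can give only one regioisomer, and the excess AlCl3 then cleaves one methyl ether ortho to the new ketone through a six-membered aluminium chelate (chelation-directed demethylation).

Step 2
Reactants: 4 4-(2-hydroxy-4,6-dimethoxyphenyl)-4-oxobutanoic acid
Product: 5 4-(2-hydroxy-4,6-dimethoxyphenyl)-N-methoxy-N-methyl-4-oxobutanamide
Conditions: MeNH(OMe)·HCl, EDC·HCl, N-methylmorpholine, CH2Cl2, 0 °C → rt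
Reagents that add atoms: N,O-dimethylhydroxylamine hydrochloride, CNOC.Cl
Why: Carbodiimide amide coupling in which the amine outcompetes the hydrogen-bonded, weakly nucleophilic ortho-acyl phenol, and installing the N-methoxy-N-methyl amide here removes any later ester hydrolysis on a base-sensitive flavone.

Step 3
Reactants: 5 4-(2-hydroxy-4,6-dimethoxyphenyl)-N-methoxy-N-methyl-4-oxobutanamide; 6 4-(benzyloxy)benzoyl chloride
Product: 7 3,5-dimethoxy-2-{4-[methoxy(methyl)amino]-4-oxobutanoyl}phenyl 4-(benzyloxy)benzoate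
Conditions: Et3N, DMAP (cat.), CH2Cl2, 0 °C → rt
Reagents that add atoms: none
Why: DMAP-catalysed O-acylation (esterification with an acid chloride) of the only free hydroxyl group.

Step 4
Reactants: 7 3,5-dimethoxy-2-{4-[methoxy(methyl)amino]-4-oxobutanoyl}phenyl 4-(benzyloxy)benzoate
Product: 9 2-{2-[4-(benzyloxy)phenyl]-5,7-dimethoxy-4-oxo-4H-chromen-3-yl}-N-methoxy-N-methylacetamide, via racemic 1,3-diketone 8 (not isolated)
Conditions: LiN(SiMe3)2 (3 equiv), THF, −78 → 0 °C; AcOH; then TsOH·H2O (cat.), toluene, 100 °C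
Reagents that add atoms: none
Why: Baker–Venkataraman rearrangement, in which the ketone enolate (a more acidic site than the amide CH2) takes over the aroyl group through a six-membered transition state, and the racemic 2-substituted 1,3-diketone, whose stereocentre vanishes again, undergoes acid-catalysed cyclodehydration to the 3-substituted flavone under conditions that spare the benzyl ether and the amide.

Step 5
Reactants: 9 2-{2-[4-(benzyloxy)phenyl]-5,7-dimethoxy-4-oxo-4H-chromen-3-yl}-N-methoxy-N-methylacetamide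
Product: 11 2-[4-(benzyloxy)phenyl]-3-[(3E)-4-(dimethylamino)-2-oxobut-3-en-1-yl]-5,7-dimethoxy-4H-chromen-4-one, via terminal ynone 10 (not isolated)
Conditions: HC≡CMgBr (3 equiv), THF, 0 °C → rt; cold aq. NaHSO4, extraction; then Me2NH (2 M in THF), 0 °C
Reagents that add atoms: ethynylmagnesium bromide, C#C[Mg]Br; dimethylamine, CNC
Why: Weinreb ketone synthesis (the magnesium chelate stops over-addition and the vinylogous-ester C4 carbonyl is far less electrophilic) followed by aza-Michael addition of Me2NH to the ynone, which gives the thermodynamically preferred (E)-enaminone and avoids the regiochemical ambiguity of condensing a methyl ketone with an amide acetal next to the more acidic CH2.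

Step 6
Reactants: 11 2-[4-(benzyloxy)phenyl]-3-[(3E)-4-(dimethylamino)-2-oxobut-3-en-1-yl]-5,7-dimethoxy-4H-chromen-4-one
Product: 12 2-[4-(benzyloxy)phenyl]-3-[(1Z,3E)-2-(tert-butyldimethylsilyloxy)-4-(dimethylamino)buta-1,3-dien-1-yl]-5,7-dimethoxy-4H-chromen-4-one
Conditions: KN(SiMe3)2, THF, −78 °C; TBSCl, −78 °C → rt; filtration under argon, used crude
Reagents that add atoms: tert-butyldimethylsilyl chloride, CC(C)(C)[Si](C)(C)Cl
Why: Deprotonation at the only enolisable position and O-silylation of the potassium enolate, the standard preparation of 1-amino-3-siloxy dienes, should favour the (Z)-enol ether because the bulky chromonyl group then lies trans to the aminovinyl arm and points outward in the s-cis diene.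

Step 7
Reactants: 13 2,4,6-trihydroxyacetophenone
Product: 14 1-[2,4-bis(benzyloxy)-6-hydroxyphenyl]ethan-1-one
Conditions: BnBr (2.1 equiv), K2CO3, DMF, rt → 50 °C
Reagents that add atoms: benzyl bromide, BrCc1ccccc1
Why: Williamson ether synthesis limited to two equivalents of halide, the last hydroxyl group being tied up in a hydrogen bond to the ketone and therefore the least nucleophilic.

Step 8
Reactants: 14 1-[2,4-bis(benzyloxy)-6-hydroxyphenyl]ethan-1-one
Product: 16 5,7-bis(benzyloxy)-2-methyl-4H-chromen-4-one, via 1,3-diketone 15 (not isolated)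
Conditions: NaH, EtOAc, THF, reflux; AcOH; then TsOH·H2O (cat.), toluene, 80 °C
Reagents that add atoms: ethyl acetate, CCOC(C)=O
Why: Crossed Claisen condensation of the ketone enolate with ethyl acetate followed by acid-catalysed cyclodehydration of the 1,3-diketone, the classical entry to 2-methylchromones.

Step 9
Reactants: 16 5,7-bis(benzyloxy)-2-methyl-4H-chromen-4-one
Product: 17 5,7-bis(benzyloxy)-4-oxo-4H-chromene-2-carbaldehyde
Conditions: SeO2 (1.5 equiv), 1,4-dioxane, reflux
Reagents that add atoms: selenium dioxide, O=[Se]=O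
Why: Riley oxidation of the C2 methyl group, which is vinylogously activated by the C4 carbonyl (ene reaction, then 2,3-sigmatropic shift), a transformation established for alkoxy-substituted 2-methylchromones.

Step 10
Reactants: 17 5,7-bis(benzyloxy)-4-oxo-4H-chromene-2-carbaldehyde
Product: 18 5,7-bis(benzyloxy)-2-ethynyl-4H-chromen-4-one
Conditions: Me3SiCHN2, LiN(iPr)2, THF, −78 °C; then 17, −78 → 0 °C
Reagents that add atoms: (trimethylsilyl)diazomethane, C[Si](C)(C)C=[N+]=[N-]
Why: Colvin rearrangement, in which the lithiated diazo compound adds to the aldehyde (by far the most electrophilic carbonyl), loss of LiOSiMe3 and N2 gives an alkylidene carbene whose 1,2-hydrogen shift delivers the terminal alkyne, and the aprotic cold medium avoids the alcohol addition to the activated alkyne that carbonate in methanol would invite.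

Step 11
Reactants: 12 2-[4-(benzyloxy)phenyl]-3-[(1Z,3E)-2-(tert-butyldimethylsilyloxy)-4-(dimethylamino)buta-1,3-dien-1-yl]-5,7-dimethoxy-4H-chromen-4-one; 18 5,7-bis(benzyloxy)-2-ethynyl-4H-chromen-4-one
Product: 20 5,7-bis(benzyloxy)-2-[3-{2-[4-(benzyloxy)phenyl]-5,7-dimethoxy-4-oxo-4H-chromen-3-yl}-4-(tert-butyldimethylsilyloxy)phenyl]-4H-chromen-4-one, via cis-aminocyclohexadiene adduct 19 (not isolated)
Conditions: 18 (1.8 equiv), BHT (trace), toluene, 100 °C, slow argon sweep; then SiO2, CH2Cl2, rt
Reagents that add atoms: none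
Why: Proposed new method: the nitrogen lone pair and the silyl enol ether push electron density to the chromonyl-bearing diene terminus (future E-C3), which should attack the unsubstituted alkyne carbon of 18 (future E-C2, the vinylogous acceptor position of the C4 carbonyl) while the aminated terminus (future E-C6) bonds to the internal alkyne carbon (future E-C1), in a concerted but asynchronous cycloaddition or its stepwise Michael–Mannich equivalent, to give cyclohexa-1,4-diene 19. The closest known reaction type is the Diels–Alder reaction of 1-amino-3-siloxy and 1-alkoxy-3-siloxy butadienes with propiolates and ynones, followed by loss of amine or alcohol to give para-acyl phenol derivatives; a diene carrying a chromon-3-yl group at its terminus and a 2-ethynylchromone as dienophile have not been shown in it. Ring E closes in an intermolecular [4+2] mode (four diene carbons, two alkyne carbons), and base-assisted 1,4-elimination of Me2NH (loss of the doubly allylic hydrogen at E-C3, departure of nitrogen from E-C6) makes it aromatic without an oxidant. The two sp3 centres of 19 should be cis because both terminal substituents of the (1E,3Z)-diene point outward, but both are erased on aromatisation, so nothing stereochemical has to be controlled. The step needs regioselectivity (chromon-2-yl para to the siloxy group), secured by the matched polarisation of the partners and by pairing the crowded diene terminus with the bare alkyne CH, and chemoselectivity for the alkyne over the chromone C2=C3 bonds, secured by their higher substitution and vinylogous ester character. Since the released Me2NH is itself a Michael donor towards 18, the alkyne is used in excess and the amine is stripped out by the argon stream.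

Step 12
Reactants: 20 5,7-bis(benzyloxy)-2-[3-{2-[4-(benzyloxy)phenyl]-5,7-dimethoxy-4-oxo-4H-chromen-3-yl}-4-(tert-butyldimethylsilyloxy)phenyl]-4H-chromen-4-one
Product: 21 5,7-bis(benzyloxy)-2-[3-{2-[4-(benzyloxy)phenyl]-5,7-dimethoxy-4-oxo-4H-chromen-3-yl}-4-hydroxyphenyl]-4H-chromen-4-one
Conditions: Bu4NF, AcOH, THF, 0 °C
Reagents that add atoms: none
Why: Fluoride-induced cleavage of the phenolic silyl ether, buffered with acetic acid so that neither phenoxide nor basic fluoride attacks the pyrone rings.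

Step 13
Reactants: 21 5,7-bis(benzyloxy)-2-[3-{2-[4-(benzyloxy)phenyl]-5,7-dimethoxy-4-oxo-4H-chromen-3-yl}-4-hydroxyphenyl]-4H-chromen-4-one
Product: 22 5,7-dihydroxy-2-{4-hydroxy-3-[5-hydroxy-2-(4-hydroxyphenyl)-7-methoxy-4-oxo-4H-chromen-3-yl]phenyl}-4H-chromen-4-one (target)
Conditions: BCl3 (12 equiv), pentamethylbenzene (10 equiv), CH2Cl2, −78 °C → rt; aq. HCl, THF
Reagents that add atoms: none
Why: Lewis-acid ether cleavage, in which BCl3 removes the three aryl benzyl ethers in the cold with pentamethylbenzene trapping the benzyl cation before it can C-benzylate the electron-rich rings, and on warming cleaves only the C5 methyl ether of unit 1 through its six-membered chelate with the C4 carbonyl, the unchelated C7 methyl ether being inert under these conditions.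

Compound list
1 | 1,3,5-trimethoxybenzene | COc1cc(OC)cc(OC)c1 | starting material
2 | succinic anhydride | O=C1CCC(=O)O1 | starting material
3 | 4-oxo-4-(2,4,6-trimethoxyphenyl)butanoic acid | COc1cc(OC)c(C(=O)CCC(=O)O)c(OC)c1 | intermediate (not isolated)
4 | 4-(2-hydroxy-4,6-dimethoxyphenyl)-4-oxobutanoic acid | COc1cc(O)c(C(=O)CCC(=O)O)c(OC)c1 | intermediate
5 | 4-(2-hydroxy-4,6-dimethoxyphenyl)-N-methoxy-N-methyl-4-oxobutanamide | COc1cc(O)c(C(=O)CCC(=O)N(C)OC)c(OC)c1 | intermediate
6 | 4-(benzyloxy)benzoyl chloride | O=C(Cl)c1ccc(OCc2ccccc2)cc1 | starting material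
7 | 3,5-dimethoxy-2-{4-[methoxy(methyl)amino]-4-oxobutanoyl}phenyl 4-(benzyloxy)benzoate | COc1cc(OC)c(C(=O)CCC(=O)N(C)OC)c(OC(=O)c2ccc(OCc3ccccc3)cc2)c1 | intermediate
8 | 3-[4-(benzyloxy)benzoyl]-4-(2-hydroxy-4,6-dimethoxyphenyl)-N-methoxy-N-methyl-4-oxobutanamide (racemic, drawn without configuration) | COc1cc(O)c(C(=O)C(CC(=O)N(C)OC)C(=O)c2ccc(OCc3ccccc3)cc2)c(OC)c1 | intermediate (not isolated)
9 | 2-{2-[4-(benzyloxy)phenyl]-5,7-dimethoxy-4-oxo-4H-chromen-3-yl}-N-methoxy-N-methylacetamide | COc1cc(OC)c2c(=O)c(CC(=O)N(C)OC)c(-c3ccc(OCc4ccccc4)cc3)oc2c1 | intermediate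
10 | 2-[4-(benzyloxy)phenyl]-5,7-dimethoxy-3-(2-oxobut-3-yn-1-yl)-4H-chromen-4-one | C#CC(=O)Cc1c(-c2ccc(OCc3ccccc3)cc2)oc2cc(OC)cc(OC)c2c1=O | intermediate (not isolated)
11 | 2-[4-(benzyloxy)phenyl]-3-[(3E)-4-(dimethylamino)-2-oxobut-3-en-1-yl]-5,7-dimethoxy-4H-chromen-4-one | CN(C)/C=C/C(=O)Cc1c(-c2ccc(OCc3ccccc3)cc2)oc2cc(OC)cc(OC)c2c1=O | intermediate
12 | 2-[4-(benzyloxy)phenyl]-3-[(1Z,3E)-2-(tert-butyldimethylsilyloxy)-4-(dimethylamino)buta-1,3-dien-1-yl]-5,7-dimethoxy-4H-chromen-4-one | CN(C)/C=C/C(O[Si](C)(C)C(C)(C)C)=C/c1c(-c2ccc(OCc3ccccc3)cc2)oc2cc(OC)cc(OC)c2c1=O | intermediate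
13 | 2,4,6-trihydroxyacetophenone | CC(=O)c1c(O)cc(O)cc1O | starting material
14 | 1-[2,4-bis(benzyloxy)-6-hydroxyphenyl]ethan-1-one | CC(=O)c1c(O)cc(OCc2ccccc2)cc1OCc1ccccc1 | intermediate
15 | 1-[2,4-bis(benzyloxy)-6-hydroxyphenyl]butane-1,3-dione | CC(=O)CC(=O)c1c(O)cc(OCc2ccccc2)cc1OCc1ccccc1 | intermediate (not isolated)
16 | 5,7-bis(benzyloxy)-2-methyl-4H-chromen-4-one | Cc1cc(=O)c2c(OCc3ccccc3)cc(OCc3ccccc3)cc2o1 | intermediate
17 | 5,7-bis(benzyloxy)-4-oxo-4H-chromene-2-carbaldehyde | O=Cc1cc(=O)c2c(OCc3ccccc3)cc(OCc3ccccc3)cc2o1 | intermediate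
18 | 5,7-bis(benzyloxy)-2-ethynyl-4H-chromen-4-one | C#Cc1cc(=O)c2c(OCc3ccccc3)cc(OCc3ccccc3)cc2o1 | intermediate
19 | 5,7-bis(benzyloxy)-2-[cis-3-{2-[4-(benzyloxy)phenyl]-5,7-dimethoxy-4-oxo-4H-chromen-3-yl}-4-(tert-butyldimethylsilyloxy)-6-(dimethylamino)cyclohexa-1,4-dien-1-yl]-4H-chromen-4-one (racemic, relative configuration shown) | CN(C)[C@@H]1C=C(O[Si](C)(C)C(C)(C)C)[C@H](c2c(-c3ccc(OCc4ccccc4)cc3)oc3cc(OC)cc(OC)c3c2=O)C=C1c1cc(=O)c2c(OCc3ccccc3)cc(OCc3ccccc3)cc2o1 | intermediate (not isolated)
20 | 5,7-bis(benzyloxy)-2-[3-{2-[4-(benzyloxy)phenyl]-5,7-dimethoxy-4-oxo-4H-chromen-3-yl}-4-(tert-butyldimethylsilyloxy)phenyl]-4H-chromen-4-one | COc1cc(OC)c2c(=O)c(-c3cc(-c4cc(=O)c5c(OCc6ccccc6)cc(OCc6ccccc6)cc5o4)ccc3O[Si](C)(C)C(C)(C)C)c(-c3ccc(OCc4ccccc4)cc3)oc2c1 | intermediate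
21 | 5,7-bis(benzyloxy)-2-[3-{2-[4-(benzyloxy)phenyl]-5,7-dimethoxy-4-oxo-4H-chromen-3-yl}-4-hydroxyphenyl]-4H-chromen-4-one | COc1cc(OC)c2c(=O)c(-c3cc(-c4cc(=O)c5c(OCc6ccccc6)cc(OCc6ccccc6)cc5o4)ccc3O)c(-c3ccc(OCc4ccccc4)cc3)oc2c1 | intermediate
22 | 5,7-dihydroxy-2-{4-hydroxy-3-[5-hydroxy-2-(4-hydroxyphenyl)-7-methoxy-4-oxo-4H-chromen-3-yl]phenyl}-4H-chromen-4-one | COc1cc(O)c2c(=O)c(-c3cc(-c4cc(=O)c5c(O)cc(O)cc5o4)ccc3O)c(-c3ccc(O)cc3)oc2c1 | target

Total step count: 13. Longest linear sequence: 9 steps (steps 1–6, then 11–13). The dienophile branch (steps 7–10) runs in parallel.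

Steps most likely to fail

Step 11 (proposed new method). The cycloaddition at the crowded chromonyl-bearing diene terminus may be slower than hydrolysis or thermal decay of the diene. The amine released on aromatisation may also consume the ethynylchromone by conjugate addition. The fallback uses known reaction types only, sets out from diene 12 and ketone 14, and comes back to the route at 20. Diene 12 is heated with a large excess of methyl propiolate. This small, cheap acceptor alkyne is one for which the benzannulation is established, and its excess also absorbs the amine. The cis-aminocyclohexadiene ester F1 loses dimethylamine to give methyl 3-{2-[4-(benzyloxy)phenyl]-5,7-dimethoxy-4-oxo-4H-chromen-3-yl}-4-(tert-butyldimethylsilyloxy)benzoate F2. Crossed Claisen condensation of this ester with 14, deprotonated in situ (LiN(SiMe3)2, THF, −78 °C → rt), gives the 1,3-diketone F3. TsOH-catalysed cyclodehydration in toluene then builds the unit 2 chromone after ring E instead of before it and gives 20. Any material that loses silicon on the way is 21 and joins at step 13.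

Step 10. The lithiated diazo reagent or the lithium silanolate formed with the alkyne may attack the pyrone ring and open it, or may add to the activated alkyne once it is formed. The fallback sets out from aldehyde 17 and comes back at alkyne 18 without any carbon nucleophile or strong base. Ramirez olefination (CBr4, PPh3, CH2Cl2, 0 °C) gives 5,7-bis(benzyloxy)-2-(2,2-dibromovinyl)-4H-chromen-4-one F4. Hydrogenolysis with Bu3SnH and Pd(PPh3)4 removes the less hindered bromine, the one trans to the chromone, to give 5,7-bis(benzyloxy)-2-[(Z)-2-bromovinyl]-4H-chromen-4-one F5. Anti-elimination of hydrogen bromide with Bu4NF in DMF then gives 18.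

Step 9. The C–H oxidation may stall, run on to the carboxylic acid, or touch the benzylic CH2 groups of the ethers in hot SeO2. The fallback sets out from ketone 14 and comes back at aldehyde 17, replacing steps 8 and 9 by introducing the C2 carbon already oxidised. Claisen condensation with diethyl oxalate (NaOEt, EtOH) gives ethyl 4-[2,4-bis(benzyloxy)-6-hydroxyphenyl]-2,4-dioxobutanoate F6. Acid-catalysed cyclodehydration (HCl, EtOH) gives ethyl 5,7-bis(benzyloxy)-4-oxo-4H-chromene-2-carboxylate F7. NaBH4 in EtOH/THF reduces the activated ester to 5,7-bis(benzyloxy)-2-(hydroxymethyl)-4H-chromen-4-one F8, and MnO2 in CH2Cl2 oxidises this alcohol to 17.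

Further compounds
F1 | step 11 | methyl cis-3-{2-[4-(benzyloxy)phenyl]-5,7-dimethoxy-4-oxo-4H-chromen-3-yl}-4-(tert-butyldimethylsilyloxy)-6-(dimethylamino)cyclohexa-1,4-diene-1-carboxylate (racemic, relative configuration shown) | CN(C)[C@@H]1C=C(O[Si](C)(C)C(C)(C)C)[C@H](c2c(-c3ccc(OCc4ccccc4)cc3)oc3cc(OC)cc(OC)c3c2=O)C=C1C(=O)OC
F2 | step 11 | methyl 3-{2-[4-(benzyloxy)phenyl]-5,7-dimethoxy-4-oxo-4H-chromen-3-yl}-4-(tert-butyldimethylsilyloxy)benzoate | COC(=O)c1ccc(O[Si](C)(C)C(C)(C)C)c(-c2c(-c3ccc(OCc4ccccc4)cc3)oc3cc(OC)cc(OC)c3c2=O)c1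
F3 | step 11 | 1-[2,4-bis(benzyloxy)-6-hydroxyphenyl]-3-[3-{2-[4-(benzyloxy)phenyl]-5,7-dimethoxy-4-oxo-4H-chromen-3-yl}-4-(tert-butyldimethylsilyloxy)phenyl]propane-1,3-dione | O=C(CC(=O)c1ccc(O[Si](C)(C)C(C)(C)C)c(-c2c(-c3ccc(OCc4ccccc4)cc3)oc3cc(OC)cc(OC)c3c2=O)c1)c1c(O)cc(OCc2ccccc2)cc1OCc1ccccc1
F4 | step 10 | 5,7-bis(benzyloxy)-2-(2,2-dibromovinyl)-4H-chromen-4-one | BrC(Br)=Cc1cc(=O)c2c(OCc3ccccc3)cc(OCc3ccccc3)cc2o1
F5 | step 10 | 5,7-bis(benzyloxy)-2-[(Z)-2-bromovinyl]-4H-chromen-4-one | Br/C=C\c1cc(=O)c2c(OCc3ccccc3)cc(OCc3ccccc3)cc2o1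
F6 | step 9 | ethyl 4-[2,4-bis(benzyloxy)-6-hydroxyphenyl]-2,4-dioxobutanoate | CCOC(=O)C(=O)CC(=O)c1c(O)cc(OCc2ccccc2)cc1OCc1ccccc1
F7 | step 9 | ethyl 5,7-bis(benzyloxy)-4-oxo-4H-chromene-2-carboxylate | CCOC(=O)c1cc(=O)c2c(OCc3ccccc3)cc(OCc3ccccc3)cc2o1
F8 | step 9 | 5,7-bis(benzyloxy)-2-(hydroxymethyl)-4H-chromen-4-one | OCc1cc(=O)c2c(OCc3ccccc3)cc(OCc3ccccc3)cc2o1
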